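A small charge should not be spent on finding where a reaction stops, so read that from the runs already made.

in all of them: partner 1.35 M
- Monday's: substrate 1 M; run made earlier
- Thursday's: substrate 2.2 M; run made earlier
- flask: substrate 1.5 M; time 30 min

| run | time / min | substrate / % | target / % | isomer of the product A / % |
|---|---|---|---|---|
| Monday's | 3.00 | 7.4 | 1.5 | 85.0 |
| Monday's | 8.00 | 7.0 | 2.3 | 84.9 |
| Monday's | 15.0 | 6.9 | 2.2 | 85.2 |
| Monday's | 25.0 | 4.9 | 5.4 | 85.5 |
| Thursday's | 2.00 | 41.2 | 1.7 | 53.0 |
| Thursday's | 4.00 | 39.4 | 1.2 | 53.7 |
| Thursday's | 10.0 | 39.9 | 0.4 | 53.5 |
| Thursday's | 25.0 | 40.4 | 2.1 | 53.9 |

(standard deviation of a reading: 1 percentage point)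

- the reaction counts as stopped when no species that holds the substrate changes by six tenths of a point or more over the second half of the time

- which holds at 30 min: what has brought the reaction to rest, or that it has not come to rest (all of the substrate has reacted / forward and back rates have come level / it is still moving / the partner has run out first)
- conversion of substrate at 30 min
- amount of target at 30 min, in percent of the substrate charged
- amount of isomer of the product A at 30 min, in percent of the substrate charged

Isomer of the product A looks flat in both runs from the first readings, at 3.00 min and 2.00 min. Isomer of the product A moves by 0.5 percentage points on Monday and 0.9 points on Thursday, less than the scatter of a difference. So replace each curve by its mean, which carries an error of 0.5 points.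

Monday's mean substrate is 6.55%. That makes [substrate] 0.0655 M and, with partner used one for one, [partner] 0.416 M. Define the stall quotient, an overall equilibrium constant, as substrate consumed over [substrate][partner] at the stop. Monday's run gives 34.3 L mol⁻¹, good to 7.63%.

Thursday's mean substrate of 40.2% gives, the same way, 42.5 L mol⁻¹. The two part, so ask which one cheats. Thursday's [partner], the limiting reagent there, is 0.0350 M, far less than the 1.35 M charged. It is a small difference of large numbers, so its error is 31.5%. The gap between the quotients lies inside that error, and Monday's error is smaller, so trust Monday's.

Solve the quotient for this flask. Monday's value gives a conversion of 81.5%, Thursday's 82.6%. Monday's last readings stay in its means as scatter, though target at 5.4% stands 3.2 points above the reading before it and substrate at 4.9% stands 2 points below; that is a judgement, not a proof. Monday's mean shares of what was consumed then give target 2.48% and isomer of the product A 74.2%. This flask's substrate charge lies between those of the two runs, and their first readings came well before the second half of this flask's time, so reckon this flask at rest by then, with forward and back rates level.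

The forecast says it is still moving, with conversion 81%, target 5% and isomer of the product A 72%, on the ground that “the substrate and target are still drifting by more than 0.6 points”.

In the flask at 30 min, forward and back rates have come level: conversion 81.4%, target 2.39%, isomer of the product A 74.7%.

    substrate + partner ⇌ isomer of the product A (K = 31.0 L mol⁻¹, k = 0.120 L mol⁻¹ s⁻¹)
    target ⇌ isomer of the product B (K = 1.80, k = 0.170 s⁻¹)
    substrate + partner ⇌ target (K = 0.990 L mol⁻¹, k = 0.840 L mol⁻¹ s⁻¹)

The forecast and the flask part on the ending: substrate in the flask stands at 18.6% at 15.0 min and at 18.6% at 30.0 min. Now take the neighbour flask, with 0.38 M of substrate and the same partner. Monday's quotient leaves 2.88% of its substrate. The neighbour flask holds 2.93% of substrate at 30.0 min, a conversion of 97.1%.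

(The numbers in the tables stem from a simulated flask for an exercise, noise included.)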